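Retrosynthesis: after the five benzyl groups and a temporary oxygen at C6 of the upper chroman (removed through its triflate) are taken off, the upper pyran is cut at O1–C2 (Mitsunobu) and at O1–C8a, the oxygen that a Baeyer–Villiger step inserts.
Enabling feature: without O1, atoms C2, C3, C4, C4a and C8a of the upper chroman are the five-membered ring of a trans-2,3-diaryl-indan-1-one. Its carbonyl-flanked carbon equilibrates to trans, and a methoxymethoxy group para to the ring-fusion carbon C7a is carried so that this aryl carbon, not the benzylic C2, migrates to oxygen.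
The indanone is cut at C2–aryl (Pd α-arylation with the catechol-ring triflate) and at C3–C3a (reductive Heck of a 2'-bromochalcone). The chalcone C=C divides into a bromoacetophenone and the (R)-isoflavan aldehyde, itself cut at O1–C8a (Pd etherification) and C3–C4 (Evans alkylation).
Forward ring order: lower pyran, indanone five-membered ring, ring expansion to the six-membered lactone, upper pyran.
Stereochemistry: lower C3 (R) comes from (R)-4-benzyloxazolidin-2-one; upper C4 (S) is the indanone C3 set in the ligand-controlled reductive Heck step, with the minor diastereomer removed; upper C3 (R) comes from thermodynamic trans control at the indanone C2 and passes through the oxygen insertion with retention.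

Key step: step 21

Notation: Bn = benzyl; MOM = methoxymethyl; ArB = 2,3-bis(benzyloxy)-4-methoxyphenyl; ArC = 4-(benzyloxy)-2-[(3R)-7-(benzyloxy)-3,4-dihydro-2H-chromen-3-yl]-6-methoxyphenyl.
Assumption: the sense of induction of the chiral bisphosphine in step 19 has to be confirmed on this substrate. The ligand enantiomer taken is the one that favours the (3S)-indanone. The C3 epimer is a diastereomer and is removed by chromatography.

Step 1
Reactants: 1 2-bromo-4-hydroxybenzaldehyde
Product: 2 4-(benzyloxy)-2-bromobenzaldehyde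
Conditions: BnBr, K2CO3, DMF, rt
Reagents that add atoms: benzyl bromide, BrCc1ccccc1
Why: Williamson etherification of the phenoxide, the only acidic site, with benzyl bromide.

Step 2
Reactants: 2 4-(benzyloxy)-2-bromobenzaldehyde
Product: 3 [4-(benzyloxy)-2-bromophenyl]methanol
Conditions: NaBH4, MeOH–THF, 0 °C
Reagents that add atoms: none
Why: Borohydride reduction of the aldehyde, to which the aryl bromide and the benzyl ether are inert.

Step 3
Reactants: 3 [4-(benzyloxy)-2-bromophenyl]methanol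
Product: 4 4-(benzyloxy)-2-bromo-1-(bromomethyl)benzene
Conditions: PBr3, CH2Cl2, 0 °C
Reagents that add atoms: phosphorus tribromide, BrP(Br)Br
Why: Conversion of the benzylic alcohol into the bromide through its phosphite ester (SN2 displacement by bromide), under conditions that leave the aryl ether untouched.

Step 4
Reactants: 5 methyl 2,4-dihydroxy-6-methylbenzoate (methyl orsellinate)
Product: 6 methyl 4-(benzyloxy)-2-hydroxy-6-methylbenzoate
Conditions: BnBr (1.05 equiv), K2CO3, acetone, reflux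
Reagents that add atoms: benzyl bromide, BrCc1ccccc1
Why: Regioselective Williamson etherification: the 2-hydroxyl is locked in a hydrogen bond to the ester carbonyl, so only the 4-phenoxide should be benzylated.

Step 5
Reactants: 6 methyl 4-(benzyloxy)-2-hydroxy-6-methylbenzoate
Product: 7 methyl 4-(benzyloxy)-2-methoxy-6-methylbenzoate
Conditions: MeI, K2CO3, DMF, 60 °C
Reagents that add atoms: iodomethane, CI
Why: Williamson methylation of the remaining chelated phenol under more forcing conditions fixes the methoxy group next to the carbon that later carries the upper chroman.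

Step 6
Reactants: 7 methyl 4-(benzyloxy)-2-methoxy-6-methylbenzoate
Product: 9 2-[5-(benzyloxy)-3-methoxy-2-(methoxycarbonyl)phenyl]acetic acid, via benzylic lithium species 8 (not isolated)
Conditions: LiN(iPr)2, THF, −78 °C; then CO2; aq. HCl work-up
Reagents that add atoms: carbon dioxide, O=C=O
Why: Lateral lithiation of the ortho-toluate (benzylic anion stabilised by the ortho ester) followed by carboxylation should give the homophthalic half ester, the hindered ester and the benzyl ether being inert to the amide base at −78 °C.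

Step 7
Reactants: 9 2-[5-(benzyloxy)-3-methoxy-2-(methoxycarbonyl)phenyl]acetic acid
Product: 11 methyl 4-(benzyloxy)-2-{2-[(4R)-4-benzyl-2-oxo-1,3-oxazolidin-3-yl]-2-oxoethyl}-6-methoxybenzoate, via mixed pivalic anhydride 10 (not isolated)
Conditions: t-BuCOCl, Et3N, THF, −20 °C; then (R)-4-benzyloxazolidin-2-one, LiCl, rt
Reagents that add atoms: (R)-4-benzyl-1,3-oxazolidin-2-one, O=C1N[C@H](Cc2ccccc2)CO1
Why: N-Acylation of the oxazolidinone through the mixed anhydride under LiCl/Et3N activation, in which the 2,6-disubstituted aryl ester is too hindered to compete.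

Step 8
Reactants: 11 methyl 4-(benzyloxy)-2-{2-[(4R)-4-benzyl-2-oxo-1,3-oxazolidin-3-yl]-2-oxoethyl}-6-methoxybenzoate; 4 4-(benzyloxy)-2-bromo-1-(bromomethyl)benzene
Product: 13 methyl 4-(benzyloxy)-2-{(2R)-1-[(4R)-4-benzyl-2-oxo-1,3-oxazolidin-3-yl]-3-[4-(benzyloxy)-2-bromophenyl]-1-oxopropan-2-yl}-6-methoxybenzoate, via sodium Z-enolate 12 (not isolated)
Conditions: NaN(SiMe3)2, THF, −78 °C; then 4, −78 → −40 °C
Reagents that add atoms: none
Why: Evans asymmetric alkylation: the chelated Z-enolate is alkylated by the benzylic bromide on the face opposite the 4-benzyl group of the (R)-auxiliary, which should set the new centre (R), the future C3 of the lower chroman.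

Step 9
Reactants: 13 methyl 4-(benzyloxy)-2-{(2R)-1-[(4R)-4-benzyl-2-oxo-1,3-oxazolidin-3-yl]-3-[4-(benzyloxy)-2-bromophenyl]-1-oxopropan-2-yl}-6-methoxybenzoate
Product: 14 (2R)-3-[4-(benzyloxy)-2-bromophenyl]-2-[5-(benzyloxy)-2-(hydroxymethyl)-3-methoxyphenyl]propan-1-ol
Conditions: LiAlH4, THF, 0 °C → rt
Reagents that add atoms: none
Why: Hydride reduction cleaves the imide to the primary alcohol and reduces the hindered ester to the benzylic alcohol; the α-aryl centre is not enolised under these conditions and the aryl bromide should survive at this temperature.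

Step 10
Reactants: 14 (2R)-3-[4-(benzyloxy)-2-bromophenyl]-2-[5-(benzyloxy)-2-(hydroxymethyl)-3-methoxyphenyl]propan-1-ol
Product: 15 {4-(benzyloxy)-2-[(3R)-7-(benzyloxy)-3,4-dihydro-2H-chromen-3-yl]-6-methoxyphenyl}methanol
Conditions: Pd(OAc)2, 2-(di-tert-butylphosphino)-1,1'-binaphthyl, Cs2CO3, toluene, 70 °C
Reagents that add atoms: none
Why: Palladium-catalysed intramolecular C–O coupling (Buchwald–Hartwig etherification) of the aryl bromide with the primary alkoxide closes the lower pyran as a six-membered ring, whereas the benzylic hydroxyl could only give an eight-membered ring.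

Step 11
Reactants: 15 {4-(benzyloxy)-2-[(3R)-7-(benzyloxy)-3,4-dihydro-2H-chromen-3-yl]-6-methoxyphenyl}methanol
Product: 16 4-(benzyloxy)-2-[(3R)-7-(benzyloxy)-3,4-dihydro-2H-chromen-3-yl]-6-methoxybenzaldehyde
Conditions: MnO2, CH2Cl2, rt
Reagents that add atoms: none
Why: Chemoselective MnO2 oxidation of the electron-rich benzylic alcohol to the aldehyde, which leaves the ethers and the stereocentre untouched.

Step 12
Reactants: 17 1-(3,4-dihydroxyphenyl)ethan-1-one
Product: 18 1-[3-hydroxy-4-(methoxymethoxy)phenyl]ethan-1-one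
Conditions: MOMCl (1.0 equiv), K2CO3, acetone, 0 °C → rt
Reagents that add atoms: chloromethyl methyl ether, COCCl
Why: Regioselective O-alkylation: the 4-hydroxyl, para to the acetyl group, is the more acidic and should be alkylated first under weak base.

Step 13
Reactants: 18 1-[3-hydroxy-4-(methoxymethoxy)phenyl]ethan-1-one
Product: 19 1-[3-(benzyloxy)-4-(methoxymethoxy)phenyl]ethan-1-one
Conditions: BnBr, K2CO3, DMF, 50 °C
Reagents that add atoms: benzyl bromide, BrCc1ccccc1
Why: Williamson etherification of the remaining phenol.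

Step 14
Reactants: 19 1-[3-(benzyloxy)-4-(methoxymethoxy)phenyl]ethan-1-one
Product: 20 1-[5-(benzyloxy)-2-bromo-4-(methoxymethoxy)phenyl]ethan-1-one
Conditions: NBS, MeCN, rt, dark
Reagents that add atoms: N-bromosuccinimide, BrN1C(=O)CCC1=O
Why: Electrophilic aromatic bromination at the position para to the benzyloxy group and ortho to the acetyl group, the pattern known for 3,4-dialkoxyacetophenones.

Step 15
Reactants: 21 2,3-dihydroxy-4-methoxybenzaldehyde
Product: 22 2,3-bis(benzyloxy)-4-methoxybenzaldehyde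
Conditions: BnBr (2.5 equiv), K2CO3, DMF, 60 °C
Reagents that add atoms: benzyl bromide, BrCc1ccccc1
Why: Double Williamson etherification of the catechol.

Step 16
Reactants: 22 2,3-bis(benzyloxy)-4-methoxybenzaldehyde
Product: 24 2,3-bis(benzyloxy)-4-methoxyphenol, via aryl formate 23 (not isolated)
Conditions: mCPBA, CH2Cl2, rt; then K2CO3 (cat.), MeOH
Reagents that add atoms: 3-chloroperbenzoic acid, OOC(=O)c1cccc(Cl)c1
Why: Dakin-type Baeyer–Villiger oxidation of the electron-rich benzaldehyde (aryl migration to oxygen) followed by methanolysis of the aryl formate.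

Step 17
Reactants: 24 2,3-bis(benzyloxy)-4-methoxyphenol
Product: 25 2,3-bis(benzyloxy)-4-methoxyphenyl trifluoromethanesulfonate
Conditions: Tf2O, pyridine, CH2Cl2, 0 °C
Reagents that add atoms: trifluoromethanesulfonic anhydride, O=S(=O)(OS(=O)(=O)C(F)(F)F)C(F)(F)F
Why: O-Sulfonylation of the phenol gives the aryl electrophile for the later α-arylation.

Step 18
Reactants: 20 1-[5-(benzyloxy)-2-bromo-4-(methoxymethoxy)phenyl]ethan-1-one; 16 4-(benzyloxy)-2-[(3R)-7-(benzyloxy)-3,4-dihydro-2H-chromen-3-yl]-6-methoxybenzaldehyde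
Product: 27 (2E)-1-[5-(benzyloxy)-2-bromo-4-(methoxymethoxy)phenyl]-3-ArC-prop-2-en-1-one, via aldol adduct 26 (not isolated)
Conditions: KOH (aq.), EtOH–THF, rt
Reagents that add atoms: none
Why: Claisen–Schmidt condensation: the ketone enolate adds to the non-enolisable aldehyde and the aldol loses water to give the conjugated (E)-enone.

Step 19
Reactants: 27 (2E)-1-[5-(benzyloxy)-2-bromo-4-(methoxymethoxy)phenyl]-3-ArC-prop-2-en-1-one
Product: 28 (3S)-6-(benzyloxy)-5-(methoxymethoxy)-3-ArC-2,3-dihydro-1H-inden-1-one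
Conditions: Pd(OAc)2, 3,5-Xyl-MeO-BIPHEP (enantiomer giving the (3S)-indanone), HCO2Na, DMF, 80 °C
Reagents that add atoms: none
Why: Intramolecular reductive Heck cyclisation (oxidative addition into C–Br, carbopalladation of the enone with C–C bond formation at the β-carbon, formate reduction of the palladium enolate), a known route from 2'-halochalcones to 3-aryl-indan-1-ones; the chiral bisphosphine controls the enone face and hence C3, and the minor C3 epimer, a diastereomer because of the fixed chroman centre, is removed by chromatography.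

Step 20
Reactants: 28 (3S)-6-(benzyloxy)-5-(methoxymethoxy)-3-ArC-2,3-dihydro-1H-inden-1-one; 25 2,3-bis(benzyloxy)-4-methoxyphenyl trifluoromethanesulfonate
Product: 29 (2R,3S)-6-(benzyloxy)-2-ArB-5-(methoxymethoxy)-3-ArC-2,3-dihydro-1H-inden-1-one (trans)
Conditions: Pd2(dba)3, XPhos, NaOtBu, toluene, 80 °C
Reagents that add atoms: none
Why: Palladium-catalysed α-arylation of the indanone enolate with the aryl triflate, a reaction type known to convert 3-aryl-indan-1-ones into trans-2,3-diaryl-indan-1-ones; C2 should be set (R), trans to the C3 aryl group, by coupling anti to that group and by base-mediated equilibration of the acidic C2–H.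

Step 21
Reactants: 29 (2R,3S)-6-(benzyloxy)-2-ArB-5-(methoxymethoxy)-3-ArC-2,3-dihydro-1H-inden-1-one
Product: 30 (3R,4S)-7-(benzyloxy)-3-ArB-6-(methoxymethoxy)-4-ArC-3,4-dihydro-2H-chromen-2-one (trans)
Conditions: mCPBA, CH2Cl2, 0 °C → rt
Reagents that add atoms: 3-chloroperbenzoic acid, OOC(=O)c1cccc(Cl)c1
Why: The peracid adds to the C1 carbonyl to give the Criegee adduct, and the ring-fusion aryl carbon C7a migrates to the proximal peroxide oxygen with loss of 3-chlorobenzoate, so that oxygen is inserted between C1 and C7a (the future O1–C8a bond). The closest known reaction is the Baeyer–Villiger ring expansion of 3-aryl-indan-1-ones to 4-aryl-3,4-dihydrocoumarins. The six-membered lactone arises by ring expansion of the cyclopentanone through this 1,2-shift and not by a cyclisation, and no bond to C2 or C3 is broken. No stereocentre is formed; C2 and C3 keep their trans (2R,3S) arrangement, which is named (3R,4S) in the lactone. The step needs migration of aryl C7a in preference to the benzylic C2, and oxidation of the ketone in preference to the electron-rich rings; the methoxymethoxy group at C5, para to C7a, stabilises the cyclohexadienyl-like transition state of aryl migration and should raise the rate enough for 3-chloroperbenzoic acid near room temperature to suffice.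

Step 22
Reactants: 30 (3R,4S)-7-(benzyloxy)-3-ArB-6-(methoxymethoxy)-4-ArC-3,4-dihydro-2H-chromen-2-one
Product: 31 (2R,3S)-2-ArB-3-[4-(benzyloxy)-2-hydroxy-5-(methoxymethoxy)phenyl]-3-ArC-propan-1-ol
Conditions: LiAlH4, THF, 0 °C, under argon
Reagents that add atoms: none
Why: Hydride reduction of the aryl lactone to the primary alcohol and the phenol, fast enough at 0 °C that the α-aryl centre should not epimerise.

Step 23
Reactants: 31 (2R,3S)-2-ArB-3-[4-(benzyloxy)-2-hydroxy-5-(methoxymethoxy)phenyl]-3-ArC-propan-1-ol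
Product: 32 (3R,4S)-7-(benzyloxy)-3-ArB-6-(methoxymethoxy)-4-ArC-3,4-dihydro-2H-chromene
Conditions: PPh3, DIAD, THF, 0 °C → rt
Reagents that add atoms: none
Why: Intramolecular Mitsunobu etherification: the phenol displaces the activated primary hydroxyl (6-exo-tet) to close the upper pyran, and neither stereocentre takes part in the substitution.

Step 24
Reactants: 32 (3R,4S)-7-(benzyloxy)-3-ArB-6-(methoxymethoxy)-4-ArC-3,4-dihydro-2H-chromene
Product: 33 (3R,4S)-7-(benzyloxy)-3-ArB-4-ArC-3,4-dihydro-2H-chromen-6-ol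
Conditions: HCl (3 M aq.), MeOH–THF, 45 °C
Reagents that add atoms: none
Why: Acid-catalysed acetal exchange removes the methoxymethyl group, the benzyl ethers and both chroman rings being stable to dilute acid.

Step 25
Reactants: 33 (3R,4S)-7-(benzyloxy)-3-ArB-4-ArC-3,4-dihydro-2H-chromen-6-ol
Product: 34 (3R,4S)-7-(benzyloxy)-3-ArB-4-ArC-3,4-dihydro-2H-chromen-6-yl trifluoromethanesulfonate
Conditions: Tf2O, pyridine, CH2Cl2, 0 °C
Reagents that add atoms: trifluoromethanesulfonic anhydride, O=S(=O)(OS(=O)(=O)C(F)(F)F)C(F)(F)F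
Why: O-Triflation of the freed phenol prepares the temporary oxygen for reductive removal.

Step 26
Reactants: 34 (3R,4S)-7-(benzyloxy)-3-ArB-4-ArC-3,4-dihydro-2H-chromen-6-yl trifluoromethanesulfonate
Product: 35 (3R,4S)-7-(benzyloxy)-3-ArB-4-ArC-3,4-dihydro-2H-chromene
Conditions: Pd(OAc)2, dppf, HCO2H, Et3N, DMF, 70 °C
Reagents that add atoms: none
Why: Palladium-catalysed reduction of the aryl triflate by formate (oxidative addition, formate-to-hydride exchange with loss of CO2, reductive elimination) removes the temporary oxygen under homogeneous conditions that should not touch the benzyl ethers.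

Step 27
Reactants: 35 (3R,4S)-7-(benzyloxy)-3-ArB-4-ArC-3,4-dihydro-2H-chromene
Product: 36 3-[(3R,4S)-7-hydroxy-4-{4-hydroxy-2-[(3R)-7-hydroxy-3,4-dihydro-2H-chromen-3-yl]-6-methoxyphenyl}-3,4-dihydro-2H-chromen-3-yl]-6-methoxybenzene-1,2-diol (CNP0227211.1)
Conditions: H2 (1 atm), Pd/C, EtOAc–MeOH, rt
Reagents that add atoms: none
Why: Hydrogenolysis of the five benzyl ethers over palladium; the diarylmethine C–C bonds and the chroman C–O bonds are not benzylic C–O bonds and should remain, so no stereocentre is affected.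

Compound list
1 | 2-bromo-4-hydroxybenzaldehyde | O=Cc1ccc(O)cc1Br | starting material
2 | 4-(benzyloxy)-2-bromobenzaldehyde | O=Cc1ccc(OCc2ccccc2)cc1Br | intermediate
3 | [4-(benzyloxy)-2-bromophenyl]methanol | OCc1ccc(OCc2ccccc2)cc1Br | intermediate
4 | 4-(benzyloxy)-2-bromo-1-(bromomethyl)benzene | BrCc1ccc(OCc2ccccc2)cc1Br | intermediate
5 | methyl 2,4-dihydroxy-6-methylbenzoate | COC(=O)c1c(C)cc(O)cc1O | starting material
6 | methyl 4-(benzyloxy)-2-hydroxy-6-methylbenzoate | COC(=O)c1c(C)cc(OCc2ccccc2)cc1O | intermediate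
7 | methyl 4-(benzyloxy)-2-methoxy-6-methylbenzoate | COC(=O)c1c(C)cc(OCc2ccccc2)cc1OC | intermediate
8 | benzylic lithium species of 7 (not isolated) | [Li]Cc1cc(OCc2ccccc2)cc(OC)c1C(=O)OC | intermediate
9 | 2-[5-(benzyloxy)-3-methoxy-2-(methoxycarbonyl)phenyl]acetic acid | COC(=O)c1c(CC(=O)O)cc(OCc2ccccc2)cc1OC | intermediate
10 | mixed pivalic anhydride of 9 (not isolated) | COC(=O)c1c(CC(=O)OC(=O)C(C)(C)C)cc(OCc2ccccc2)cc1OC | intermediate
11 | methyl 4-(benzyloxy)-2-{2-[(4R)-4-benzyl-2-oxo-1,3-oxazolidin-3-yl]-2-oxoethyl}-6-methoxybenzoate | COC(=O)c1c(CC(=O)N2[C@H](Cc3ccccc3)COC2=O)cc(OCc2ccccc2)cc1OC | intermediate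
12 | sodium Z-enolate of 11 (not isolated) | [Na+].[O-]/C(=C\c1cc(OCc2ccccc2)cc(OC)c1C(=O)OC)N1[C@H](Cc2ccccc2)COC1=O | intermediate
13 | methyl 4-(benzyloxy)-2-{(2R)-1-[(4R)-4-benzyl-2-oxo-1,3-oxazolidin-3-yl]-3-[4-(benzyloxy)-2-bromophenyl]-1-oxopropan-2-yl}-6-methoxybenzoate | COC(=O)c1c([C@@H](Cc2ccc(OCc3ccccc3)cc2Br)C(=O)N2[C@H](Cc3ccccc3)COC2=O)cc(OCc2ccccc2)cc1OC | intermediate
14 | (2R)-3-[4-(benzyloxy)-2-bromophenyl]-2-[5-(benzyloxy)-2-(hydroxymethyl)-3-methoxyphenyl]propan-1-ol | OCc1c([C@H](CO)Cc2ccc(OCc3ccccc3)cc2Br)cc(OCc2ccccc2)cc1OC | intermediate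
15 | {4-(benzyloxy)-2-[(3R)-7-(benzyloxy)-3,4-dihydro-2H-chromen-3-yl]-6-methoxyphenyl}methanol | OCc1c(OC)cc(OCc2ccccc2)cc1[C@@H]1COc2cc(OCc3ccccc3)ccc2C1 | intermediate
16 | 4-(benzyloxy)-2-[(3R)-7-(benzyloxy)-3,4-dihydro-2H-chromen-3-yl]-6-methoxybenzaldehyde | O=Cc1c(OC)cc(OCc2ccccc2)cc1[C@@H]1COc2cc(OCc3ccccc3)ccc2C1 | intermediate
17 | 1-(3,4-dihydroxyphenyl)ethan-1-one | CC(=O)c1ccc(O)c(O)c1 | starting material
18 | 1-[3-hydroxy-4-(methoxymethoxy)phenyl]ethan-1-one | CC(=O)c1ccc(OCOC)c(O)c1 | intermediate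
19 | 1-[3-(benzyloxy)-4-(methoxymethoxy)phenyl]ethan-1-one | CC(=O)c1ccc(OCOC)c(OCc2ccccc2)c1 | intermediate
20 | 1-[5-(benzyloxy)-2-bromo-4-(methoxymethoxy)phenyl]ethan-1-one | CC(=O)c1cc(OCc2ccccc2)c(OCOC)cc1Br | intermediate
21 | 2,3-dihydroxy-4-methoxybenzaldehyde | COc1ccc(C=O)c(O)c1O | starting material
22 | 2,3-bis(benzyloxy)-4-methoxybenzaldehyde | COc1ccc(C=O)c(OCc2ccccc2)c1OCc1ccccc1 | intermediate
23 | 2,3-bis(benzyloxy)-4-methoxyphenyl formate (not isolated) | COc1ccc(OC=O)c(OCc2ccccc2)c1OCc1ccccc1 | intermediate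
24 | 2,3-bis(benzyloxy)-4-methoxyphenol | COc1ccc(O)c(OCc2ccccc2)c1OCc1ccccc1 | intermediate
25 | 2,3-bis(benzyloxy)-4-methoxyphenyl trifluoromethanesulfonate | COc1ccc(OS(=O)(=O)C(F)(F)F)c(OCc2ccccc2)c1OCc1ccccc1 | intermediate
26 | 1-[5-(benzyloxy)-2-bromo-4-(methoxymethoxy)phenyl]-3-hydroxy-3-ArC-propan-1-one, both carbinol epimers (not isolated) | O=C(CC(O)c1c(OC)cc(OCc2ccccc2)cc1[C@@H]1COc2cc(OCc3ccccc3)ccc2C1)c1cc(OCc2ccccc2)c(OCOC)cc1Br | intermediate
27 | (2E)-1-[5-(benzyloxy)-2-bromo-4-(methoxymethoxy)phenyl]-3-ArC-prop-2-en-1-one | O=C(/C=C/c1c(OC)cc(OCc2ccccc2)cc1[C@@H]1COc2cc(OCc3ccccc3)ccc2C1)c1cc(OCc2ccccc2)c(OCOC)cc1Br | intermediate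
28 | (3S)-6-(benzyloxy)-5-(methoxymethoxy)-3-ArC-2,3-dihydro-1H-inden-1-one | O=C1C[C@H](c2c(OC)cc(OCc3ccccc3)cc2[C@@H]2COc3cc(OCc4ccccc4)ccc3C2)c2cc(OCOC)c(OCc3ccccc3)cc21 | intermediate
29 | (2R,3S)-6-(benzyloxy)-2-ArB-5-(methoxymethoxy)-3-ArC-2,3-dihydro-1H-inden-1-one | COc1ccc([C@@H]2C(=O)c3cc(OCc4ccccc4)c(OCOC)cc3[C@H]2c2c(OC)cc(OCc3ccccc3)cc2[C@@H]2COc3cc(OCc4ccccc4)ccc3C2)c(OCc2ccccc2)c1OCc1ccccc1 | intermediate
30 | (3R,4S)-7-(benzyloxy)-3-ArB-6-(methoxymethoxy)-4-ArC-3,4-dihydro-2H-chromen-2-one | COc1ccc([C@@H]2C(=O)Oc3cc(OCc4ccccc4)c(OCOC)cc3[C@H]2c2c(OC)cc(OCc3ccccc3)cc2[C@@H]2COc3cc(OCc4ccccc4)ccc3C2)c(OCc2ccccc2)c1OCc1ccccc1 | intermediate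
31 | (2R,3S)-2-ArB-3-[4-(benzyloxy)-2-hydroxy-5-(methoxymethoxy)phenyl]-3-ArC-propan-1-ol | COc1ccc([C@H](CO)[C@@H](c2cc(OCOC)c(OCc3ccccc3)cc2O)c2c(OC)cc(OCc3ccccc3)cc2[C@@H]2COc3cc(OCc4ccccc4)ccc3C2)c(OCc2ccccc2)c1OCc1ccccc1 | intermediate
32 | (3R,4S)-7-(benzyloxy)-3-ArB-6-(methoxymethoxy)-4-ArC-3,4-dihydro-2H-chromene | COc1ccc([C@@H]2COc3cc(OCc4ccccc4)c(OCOC)cc3[C@H]2c2c(OC)cc(OCc3ccccc3)cc2[C@@H]2COc3cc(OCc4ccccc4)ccc3C2)c(OCc2ccccc2)c1OCc1ccccc1 | intermediate
33 | (3R,4S)-7-(benzyloxy)-3-ArB-4-ArC-3,4-dihydro-2H-chromen-6-ol | COc1ccc([C@@H]2COc3cc(OCc4ccccc4)c(O)cc3[C@H]2c2c(OC)cc(OCc3ccccc3)cc2[C@@H]2COc3cc(OCc4ccccc4)ccc3C2)c(OCc2ccccc2)c1OCc1ccccc1 | intermediate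
34 | (3R,4S)-7-(benzyloxy)-3-ArB-4-ArC-3,4-dihydro-2H-chromen-6-yl trifluoromethanesulfonate | COc1ccc([C@@H]2COc3cc(OCc4ccccc4)c(OS(=O)(=O)C(F)(F)F)cc3[C@H]2c2c(OC)cc(OCc3ccccc3)cc2[C@@H]2COc3cc(OCc4ccccc4)ccc3C2)c(OCc2ccccc2)c1OCc1ccccc1 | intermediate
35 | (3R,4S)-7-(benzyloxy)-3-ArB-4-ArC-3,4-dihydro-2H-chromene | COc1ccc([C@@H]2COc3cc(OCc4ccccc4)ccc3[C@H]2c2c(OC)cc(OCc3ccccc3)cc2[C@@H]2COc3cc(OCc4ccccc4)ccc3C2)c(OCc2ccccc2)c1OCc1ccccc1 | intermediate
36 | 3-[(3R,4S)-7-hydroxy-4-{4-hydroxy-2-[(3R)-7-hydroxy-3,4-dihydro-2H-chromen-3-yl]-6-methoxyphenyl}-3,4-dihydro-2H-chromen-3-yl]-6-methoxybenzene-1,2-diol (CNP0227211.1) | COc1ccc([C@@H]2COc3cc(O)ccc3[C@H]2c2c(OC)cc(O)cc2[C@@H]2COc3cc(O)ccc3C2)c(O)c1O | target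

Total step count: 27 steps.
Longest linear sequence: 18 steps (steps 4–11, then 18–27).

Steps most likely to fail

Step 21. In the Criegee adduct the benzylic C2, which carries an electron-rich aryl group, may migrate in place of the aryl carbon C7a and give the isochromanone. The peracid may also hydroxylate the dialkoxy-substituted rings before the hindered ketone has reacted. The fallback replaces the neutral ether by a free para-phenol and uses a Dakin oxidation, in which only a hydroxy-substituted aryl group can migrate. It sets out from 29: cleavage of the MOM ether (HCl, MeOH–THF) should give (2R,3S)-6-(benzyloxy)-2-ArB-5-hydroxy-3-ArC-2,3-dihydro-1H-inden-1-one F1. Alkaline hydrogen peroxide (H2O2, aq. NaOH, THF, degassed, 0 °C) then lets the para-phenoxide drive the aryl shift, and acidification relactonises the hydroxy acid to (3R,4S)-7-(benzyloxy)-3-ArB-6-hydroxy-4-ArC-3,4-dihydro-2H-chromen-2-one F2. LiAlH4 reduction gives (2R,3S)-2-ArB-3-[4-(benzyloxy)-2,5-dihydroxyphenyl]-3-ArC-propan-1-ol F3. Mitsunobu closure, possible only for the hydroxyl ortho to the side chain, returns to the route at 33.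

Step 19. Carbopalladation at the β-carbon, which is shielded on both faces by the ortho substituents of ArC, may be slow, so that hydrodebromination or β-hydride elimination to the indenone takes over; the ligand may also fail to discriminate the enone faces. The fallback changes metal and elementary step. It sets out from 27: Miyaura borylation (B2pin2, Pd(dppf)Cl2, KOAc, dioxane, 80 °C) should give (2E)-1-[5-(benzyloxy)-4-(methoxymethoxy)-2-(4,4,5,5-tetramethyl-1,3,2-dioxaborolan-2-yl)phenyl]-3-ArC-prop-2-en-1-one F4. Rhodium-catalysed intramolecular 1,4-addition of the arylboronate to the enone ([RhCl(cod)]2, a chiral phosphoramidite, aq. K3PO4, toluene, 60 °C), a known enantioselective route to 3-aryl-indan-1-ones, then returns to the route at 28.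

Step 20. Coupling at the crowded C2 with an ortho-benzyloxy aryl triflate may be slow, so that S–O cleavage of the triflate by the alkoxide or palladium-mediated dehydrogenation of the enolate to the indenone competes. The fallback installs the aryl group before the five-membered ring is closed. It sets out from 19, 25 and 16: α-arylation of the unhindered methyl ketone 19 with 25 (Pd2(dba)3, XPhos, NaOtBu, toluene) should give 1-[3-(benzyloxy)-4-(methoxymethoxy)phenyl]-2-ArB-ethan-1-one F5. Condensation with 16 (piperidine, AcOH, toluene, Dean–Stark) gives 1-[3-(benzyloxy)-4-(methoxymethoxy)phenyl]-2-ArB-3-ArC-prop-2-en-1-one F6 as an E/Z mixture. Nazarov cyclisation (CF3CO2H, CH2Cl2) closes para to the benzyloxy group and should give the trans-indanone; the MOM ether is expected to be lost, so that after separation of the C2/C3 diastereomer the product is the phenol F1 described above. Re-protection (MOMCl, iPr2NEt, CH2Cl2) returns to the route at 29.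

Further compounds
F1 | step 21 | (2R,3S)-6-(benzyloxy)-2-ArB-5-hydroxy-3-ArC-2,3-dihydro-1H-inden-1-one | COc1ccc([C@@H]2C(=O)c3cc(OCc4ccccc4)c(O)cc3[C@H]2c2c(OC)cc(OCc3ccccc3)cc2[C@@H]2COc3cc(OCc4ccccc4)ccc3C2)c(OCc2ccccc2)c1OCc1ccccc1
F2 | step 21 | (3R,4S)-7-(benzyloxy)-3-ArB-6-hydroxy-4-ArC-3,4-dihydro-2H-chromen-2-one | COc1ccc([C@@H]2C(=O)Oc3cc(OCc4ccccc4)c(O)cc3[C@H]2c2c(OC)cc(OCc3ccccc3)cc2[C@@H]2COc3cc(OCc4ccccc4)ccc3C2)c(OCc2ccccc2)c1OCc1ccccc1
F3 | step 21 | (2R,3S)-2-ArB-3-[4-(benzyloxy)-2,5-dihydroxyphenyl]-3-ArC-propan-1-ol | COc1ccc([C@H](CO)[C@@H](c2cc(O)c(OCc3ccccc3)cc2O)c2c(OC)cc(OCc3ccccc3)cc2[C@@H]2COc3cc(OCc4ccccc4)ccc3C2)c(OCc2ccccc2)c1OCc1ccccc1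
F4 | step 19 | (2E)-1-[5-(benzyloxy)-4-(methoxymethoxy)-2-(4,4,5,5-tetramethyl-1,3,2-dioxaborolan-2-yl)phenyl]-3-ArC-prop-2-en-1-one | O=C(/C=C/c1c(OC)cc(OCc2ccccc2)cc1[C@@H]1COc2cc(OCc3ccccc3)ccc2C1)c1cc(OCc2ccccc2)c(OCOC)cc1B1OC(C)(C)C(C)(C)O1
F5 | step 20 | 1-[3-(benzyloxy)-4-(methoxymethoxy)phenyl]-2-ArB-ethan-1-one | COCOc1ccc(C(=O)Cc2ccc(OC)c(OCc3ccccc3)c2OCc2ccccc2)cc1OCc1ccccc1
F6 | step 20 | 1-[3-(benzyloxy)-4-(methoxymethoxy)phenyl]-2-ArB-3-ArC-prop-2-en-1-one (E/Z mixture) | COCOc1ccc(C(=O)C(=Cc2c(OC)cc(OCc3ccccc3)cc2[C@@H]2COc3cc(OCc4ccccc4)ccc3C2)c2ccc(OC)c(OCc3ccccc3)c2OCc2ccccc2)cc1OCc1ccccc1
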